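2950 µM·h of charged free catalyst concentration times time is, as read from epsilon's last row, the halving exposure: the exposure, charged [free catalyst]·t, that leaves half of the substrate, for substrate and coupling partner charged as in the earlier runs.

| setting | zeta | epsilon | green | ochre |
|---|---|---|---|---|
| substrate | 0.015 M | 0.015 M | 0.015 M | 0.015 M |
| coupling partner | 0.030 M | 0.030 M | 0.0300 M | 0.0300 M |
| free catalyst | 33 µM | 110 µM | 75 µM | 25 µM |
| remark | run made earlier | run made earlier |  |  |
| time |  |  | 40 h | 150 h |

- zeta (time / h: product / %, substrate / %): 1.50: 1.9, 98.6; 3.00: 4.2, 97.3; 6.00: 4.4, 96.1; 10.0: 9.0, 92.3; 20.0: 15.2, 83.6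
- epsilon (time / h: product / %, substrate / %): 4.00: 9.8, 88.5; 8.00: 20.4, 80.5; 12.0: 27.5, 71.7; 15.0: 33.2, 67.5; 20.0: 41.1, 59.6

(each reading ± 1 percentage point)

- which of the two ends with the higher amount of product, in percent of the substrate charged ("neither" if they lie within 2 percentage points) (green / ochre / neither)
- product at the end, in percent of the substrate charged, green
- product at the end, in percent of the substrate charged, ochre

We read the tables against each other. Zeta's last row stands at exposure 660 µM·h with product 15.2 %. Epsilon's first two rows stand at 440 µM·h with 9.8 % and at 880 µM·h with 20.4 %. Zeta falls between them on both counts, so within a scatter of 1 percentage point the two runs lie on one curve in exposure. Across epsilon's last row, substrate and product add up to 101 %, so the product column accounts for what the substrate column loses. That row, with 59.6 % of the substrate left, gives the halving exposure as a reading, if the substrate falls exponentially in exposure.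

Green has exposure 3000 µM·h, and ochre has 3750 µM·h. Our reckoning therefore gives 50.6 % product for green and 58.6 % for ochre, a gap of 8 points, wider than the margin of 2 points.

The forecast says ochre, with 50.5 % for green and 56 % for ochre, on the ground that “Plotting against catalyst × time overlays the runs”. Its ochre figure is lower than ours.

The flasks give 50.1 % in green and 57.3 % in ochre, so ochre ends higher.

    coupling partner + free catalyst ⇌ catalyst intermediate A (K = 3.80 /M, k = 270 /M/min)
    substrate + catalyst intermediate A ⇌ catalyst intermediate B (K = 150 /M, k = 53.0 /M/min)
    catalyst intermediate B → catalyst intermediate C (k = 2.90 /min)
    catalyst intermediate C → released group + catalyst intermediate D (k = 0.790 /min)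
    catalyst intermediate D → free catalyst + product (k = 7.40 /min)
    crystals ⇌ released group, rate k6*(cs6 - [released group]) while solid is left; crystals form when [released group] > cs6 (solubility = 1.20 mM, k = 0.0290 /min)

Green ends with 49.9 % of its substrate left at exposure 3000 µM·h, and counted backward from the substrate left, the halving exposure reads 3050 µM·h in ochre. The neighbouring flask is green left until 6.0 d, with exposure 10800 µM·h, for which our reckoning gives 92.1 % product. It holds 88.2 % product and 11.8 % substrate, so its halving exposure, counted backward from the substrate left, reads 3503 µM·h, with 56 % of its coupling partner still there, unbound.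

All runs were generated by integration for substances that don't exist.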